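Flavanone ring A (C4a–C8a) is a phloroglucinol, oxygenated at C5, C7 and C8a, and its C6 is bonded to C8'' of the apigenin unit. The route therefore grows ring A on the flavone instead of coupling two arenes: a Claisen (Dieckmann-type) condensation of a flavone-bound 3,5-dioxohexanoate joins the benzylic carbon to the ester carbon, closing and aromatising ring A and turning an unhindered aryl–CH2 bond into the crowded biaryl in one operation. The precursor is methyl 6-(tri-O-benzylapigenin-8-yl)-3,5-dioxohexanoate. The unflanked para hydroxyl of the resulting triol then receives a chiral C3 unit with inversion, and acylation closes ring C.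

Key step: step 7

Remark: Fl stands for the 5,7-bis(benzyloxy)-2-[4-(benzyloxy)phenyl]-4-oxo-4H-chromen-8-yl group (tri-O-benzylapigenin-8-yl); the aldol product of step 5 is a racemate whose carbinol centre is removed in step 6, and the diketo ester is drawn as the triketo tautomer of a largely enolised compound.

Step 1
Reactants: 1 apigenin
Product: 2 5,7-bis(benzyloxy)-2-[4-(benzyloxy)phenyl]-4H-chromen-4-one (tri-O-benzylapigenin, Fl–H)
Conditions: BnBr (4.5 equiv), K2CO3, DMF, 80 °C
Reagents that add atoms: benzyl bromide, BrCc1ccccc1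
Why: Williamson etherification of all three phenols, the hydrogen-bonded 5-OH being the slowest and driven to completion by excess benzyl bromide and heat in DMF.

Step 2
Reactants: 2 tri-O-benzylapigenin
Product: 3 5,7-bis(benzyloxy)-2-[4-(benzyloxy)phenyl]-8-iodo-4H-chromen-4-one (Fl–I)
Conditions: NIS (1.05 equiv), CF3CO2H (0.3 equiv), MeCN–CH2Cl2, 0 °C to rt, dark
Reagents that add atoms: N-iodosuccinimide, O=C1CCC(=O)N1I
Why: Electrophilic aromatic iodination of the oxygen-activated ring of the chromone: once O5 is alkylated, C8 (ortho to O7 and to the ring oxygen, para to O5) is the less encumbered activated carbon while C6 sits between two benzyloxy groups, and C3 and the 4-benzyloxyphenyl ring are markedly less nucleophilic.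

Step 3
Reactants: 3 Fl–I; 4 allyltributylstannane
Product: 5 8-allyl-5,7-bis(benzyloxy)-2-[4-(benzyloxy)phenyl]-4H-chromen-4-one (Fl–CH2CH=CH2)
Conditions: Pd(PPh3)4 (5 mol %), DMF, 90 °C
Reagents that add atoms: none
Why: Stille coupling: oxidative addition of the aryl iodide to Pd(PPh3)4, transfer of the allyl group from tin and reductive elimination give the unhindered aryl–CH2 bond that will become the biaryl axis.

Step 4
Reactants: 5 Fl–CH2CH=CH2
Product: 6 2-Fl-acetaldehyde (Fl–CH2CHO)
Conditions: OsO4 (2 mol %), NaIO4 (4 equiv), 2,6-lutidine, dioxane–H2O (3:1), rt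
Reagents that add atoms: osmium tetroxide, O=[Os](=O)(=O)=O; sodium periodate, [Na+].[O-]I(=O)(=O)=O
Why: Lemieux–Johnson oxidation: the terminal monosubstituted alkene is dihydroxylated much faster than the electron-poor, conjugated C2=C3 bond of the pyranone, and periodate cleaves the diol to the arylacetaldehyde, which would be used at once.

Step 5
Reactants: 6 Fl–CH2CHO; 7 methyl acetoacetate
Product: 9 methyl 6-Fl-5-hydroxy-3-oxohexanoate (racemate), via dilithio methyl acetoacetate 8 (not isolated)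
Conditions: 7 (1.5 equiv), LiN(iPr)2 (3.1 equiv), THF, 0 °C; then 6, −78 °C; AcOH
Reagents that add atoms: none
Why: Aldol addition of the acetoacetate dianion through its more reactive terminal carbon to the aldehyde, which at −78 °C should outrun enolisation of the aldehyde and attack on the vinylogous-ester carbonyl of the flavone; the new carbinol centre is formed without control because step 6 removes it.

Step 6
Reactants: 9 methyl 6-Fl-5-hydroxy-3-oxohexanoate
Product: 10 methyl 6-Fl-3,5-dioxohexanoate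
Conditions: Dess–Martin periodinane (1.3 equiv), CH2Cl2, 0 °C to rt
Reagents that add atoms: none
Why: Dess–Martin oxidation of the secondary alcohol under neutral, non-basic conditions should give the β,δ-diketo ester without triggering lactonisation or cyclisation.

Step 7
Reactants: 10 methyl 6-Fl-3,5-dioxohexanoate
Product: 11 5,7-bis(benzyloxy)-2-[4-(benzyloxy)phenyl]-8-(2,4,6-trihydroxyphenyl)-4H-chromen-4-one (Fl–C6H2(OH)3)
Conditions: KOtBu (3.5 equiv), degassed THF, 0 to 45 °C; then cold 1 M HCl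
Reagents that add atoms: none
Why: KOtBu converts 10 into its bis-enolate, and by proton exchange the tautomeric dianion that carries charge on the benzylic carbon C6 (acidified by the C5 carbonyl and the aryl ring) adds to the ester carbonyl C1; methoxide leaves and the 2-arylcyclohexane-1,3,5-trione enolises to the phloroglucinolate, which is protonated on work-up. The closest known reactions are the Claisen (Dieckmann-type) cyclisations of 6-aryl-5-oxohexanoates to 2-arylcyclohexane-1,3-diones and of 3,5-dioxohexanoates to phloroglucinols. Ring A is closed in a 6-exo-trig mode, and the new C6–C1 bond becomes C6–C7 of the flavanone (equivalent to C5–C6 until ring C exists). No stereocentre is created. The selectivity needed is carbon over oxygen acylation and a single ring size: C2 and C4 could only close four-membered rings, lactonisation to the 4-hydroxy-2-pyranone is reversible under alkoxide, and aromatisation makes the carbocyclic closure irreversible. The hindered base and the benzyl ethers should keep the flavone pyranone ring intact.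

Step 8
Reactants: 12 4-hydroxybenzaldehyde
Product: 13 benzyl 4-formylphenyl carbonate
Conditions: CbzCl, Et3N, CH2Cl2, 0 °C
Reagents that add atoms: benzyl chloroformate, O=C(Cl)OCc1ccccc1
Why: Acylation of the phenol with benzyl chloroformate; the carbonate makes the aryl ring a poor cation stabiliser for steps 11 and 13 and falls off in the final hydrogenolysis.

Step 9
Reactants: 13 benzyl 4-formylphenyl carbonate; 14 tert-butyl diazoacetate
Product: 15 tert-butyl 3-{4-[(benzyloxycarbonyl)oxy]phenyl}-3-oxopropanoate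
Conditions: SnCl2 (10 mol %), CH2Cl2, rt
Reagents that add atoms: none
Why: Roskamp homologation: SnCl2-promoted addition of the diazoacetate to the aldehyde, then 1,2-hydride shift with loss of N2, should give the β-keto ester directly, the acyloxy-substituted aryl group migrating less readily than hydride.

Step 10
Reactants: 15 tert-butyl 3-{4-[(benzyloxycarbonyl)oxy]phenyl}-3-oxopropanoate
Product: 16 tert-butyl (3R)-3-{4-[(benzyloxycarbonyl)oxy]phenyl}-3-hydroxypropanoate
Conditions: RuCl[(R,R)-TsDPEN](p-cymene) (1 mol %), HCO2H–Et3N (5:2), EtOAc, 30 °C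
Reagents that add atoms: none
Why: Noyori-type asymmetric transfer hydrogenation of the aryl ketone: hydride and proton are delivered through the six-membered, CH/π-organised transition state of the ruthenium amide complex, and the (R,R)-ligand should set the carbinol centre as (R) in the same sense as for acetophenone (priorities O > aryl > CH2).

Step 11
Reactants: 11 Fl–C6H2(OH)3; 16 tert-butyl (3R)-3-{4-[(benzyloxycarbonyl)oxy]phenyl}-3-hydroxypropanoate (1.1 equiv)
Product: 17 tert-butyl (3S)-3-{4-[(benzyloxycarbonyl)oxy]phenyl}-3-(4-Fl-3,5-dihydroxyphenoxy)propanoate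
Conditions: PPh3, DIAD, THF, −20 °C to rt (DIAD added last)
Reagents that add atoms: none
Why: Mitsunobu etherification: the phenoxide displaces the alkoxyphosphonium group in an SN2 step with inversion, turning (R)-16 into the (S)-ether; the para hydroxyl is the only one not flanked by the twisted, doubly ortho-substituted flavone and should take up the bulky secondary electrophile, while the carbonate-bearing aryl ring and the tert-butyl ester disfavour ionisation and β-elimination.

Step 12
Reactants: 17 the (3S)-ether diol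
Product: 18 tert-butyl (3S)-3-{4-[(benzyloxycarbonyl)oxy]phenyl}-3-[3,5-bis(benzyloxy)-4-Fl-phenoxy]propanoate
Conditions: BnOH (3 equiv), PPh3, DIAD, THF, 0 °C to rt
Reagents that add atoms: benzyl alcohol, OCc1ccccc1
Why: A second Mitsunobu etherification, now with a primary alcohol, caps the two remaining phenols under neutral conditions that leave the aryl carbonate and the β-aryloxy ester untouched, so that ring A is a trialkoxyarene with no phenol to compete in step 13.

Step 13
Reactants: 18 the dibenzylated (3S)-ether ester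
Product: 20 (2S)-5,7-bis(benzyloxy)-2-{4-[(benzyloxycarbonyl)oxy]phenyl}-6-Fl-chroman-4-one, via carboxylic acid 19 (not isolated)
Conditions: CF3CO2H–CH2Cl2 (1:3), 0 °C to rt; evaporate; (CF3CO)2O, CH2Cl2, 0 °C to rt
Reagents that add atoms: none
Why: Acidolysis of the tert-butyl ester (isobutene is lost; the free arene positions of the alkoxy rings lie between two alkoxy groups and should resist tert-butylation) and intramolecular Friedel–Crafts acylation through the mixed trifluoroacetic anhydride close ring C at either of the two equivalent carbons ortho to the ether oxygen, and the stereocentre is untouched because its C–O bond, flanked by an acyloxy-substituted aryl ring and a carbonyl-bearing chain, should not ionise.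

Step 14
Reactants: 20 the protected (2S)-flavanone–flavone
Product: 21 (2S)-5,7-dihydroxy-2-(4-hydroxyphenyl)-6-[5,7-dihydroxy-2-(4-hydroxyphenyl)-4-oxo-4H-chromen-8-yl]chroman-4-one (target, CNP0154104.1)
Conditions: H2 (1 atm), 10% Pd/C, THF–MeOH, rt
Reagents that add atoms: none
Why: Hydrogenolysis cleaves the five benzyl ethers and the benzyl carbonate (which loses CO2) in a neutral medium, so the base-sensitive C2 centre should not epimerise; the conjugated pyranone double bond, the chelated ketone and the C2–O1 bond react more slowly, and the reaction would be stopped when hydrogen uptake ends.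

Compound list
1 | apigenin | O=c1cc(-c2ccc(O)cc2)oc2cc(O)cc(O)c12 | starting material
2 | 5,7-bis(benzyloxy)-2-[4-(benzyloxy)phenyl]-4H-chromen-4-one | O=c1cc(-c2ccc(OCc3ccccc3)cc2)oc2cc(OCc3ccccc3)cc(OCc3ccccc3)c12 | intermediate
3 | 5,7-bis(benzyloxy)-2-[4-(benzyloxy)phenyl]-8-iodo-4H-chromen-4-one | O=c1cc(-c2ccc(OCc3ccccc3)cc2)oc2c(I)c(OCc3ccccc3)cc(OCc3ccccc3)c12 | intermediate
4 | allyltributylstannane | C=CC[Sn](CCCC)(CCCC)CCCC | starting material
5 | 8-allyl-5,7-bis(benzyloxy)-2-[4-(benzyloxy)phenyl]-4H-chromen-4-one | C=CCc1c(OCc2ccccc2)cc(OCc2ccccc2)c2c(=O)cc(-c3ccc(OCc4ccccc4)cc3)oc12 | intermediate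
6 | 2-{5,7-bis(benzyloxy)-2-[4-(benzyloxy)phenyl]-4-oxo-4H-chromen-8-yl}acetaldehyde | O=CCc1c(OCc2ccccc2)cc(OCc2ccccc2)c2c(=O)cc(-c3ccc(OCc4ccccc4)cc3)oc12 | intermediate
7 | methyl acetoacetate | COC(=O)CC(C)=O | starting material
8 | dilithio methyl acetoacetate (dianion, bis-enolate) | [Li+].[Li+].COC([O-])=CC([O-])=C | intermediate
9 | methyl 6-{5,7-bis(benzyloxy)-2-[4-(benzyloxy)phenyl]-4-oxo-4H-chromen-8-yl}-5-hydroxy-3-oxohexanoate (racemate) | COC(=O)CC(=O)CC(O)Cc1c(OCc2ccccc2)cc(OCc2ccccc2)c2c(=O)cc(-c3ccc(OCc4ccccc4)cc3)oc12 | intermediate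
10 | methyl 6-{5,7-bis(benzyloxy)-2-[4-(benzyloxy)phenyl]-4-oxo-4H-chromen-8-yl}-3,5-dioxohexanoate | COC(=O)CC(=O)CC(=O)Cc1c(OCc2ccccc2)cc(OCc2ccccc2)c2c(=O)cc(-c3ccc(OCc4ccccc4)cc3)oc12 | intermediate
11 | 5,7-bis(benzyloxy)-2-[4-(benzyloxy)phenyl]-8-(2,4,6-trihydroxyphenyl)-4H-chromen-4-one | Oc1cc(O)c(-c2c(OCc3ccccc3)cc(OCc3ccccc3)c3c(=O)cc(-c4ccc(OCc5ccccc5)cc4)oc23)c(O)c1 | intermediate
12 | 4-hydroxybenzaldehyde | O=Cc1ccc(O)cc1 | starting material
13 | benzyl 4-formylphenyl carbonate | O=Cc1ccc(OC(=O)OCc2ccccc2)cc1 | intermediate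
14 | tert-butyl diazoacetate | CC(C)(C)OC(=O)C=[N+]=[N-] | starting material
15 | tert-butyl 3-{4-[(benzyloxycarbonyl)oxy]phenyl}-3-oxopropanoate | CC(C)(C)OC(=O)CC(=O)c1ccc(OC(=O)OCc2ccccc2)cc1 | intermediate
16 | tert-butyl (3R)-3-{4-[(benzyloxycarbonyl)oxy]phenyl}-3-hydroxypropanoate | CC(C)(C)OC(=O)C[C@@H](O)c1ccc(OC(=O)OCc2ccccc2)cc1 | intermediate
17 | tert-butyl (3S)-3-{4-[(benzyloxycarbonyl)oxy]phenyl}-3-[3,5-dihydroxy-4-(tri-O-benzylapigenin-8-yl)phenoxy]propanoate | CC(C)(C)OC(=O)C[C@H](Oc1cc(O)c(-c2c(OCc3ccccc3)cc(OCc3ccccc3)c3c(=O)cc(-c4ccc(OCc5ccccc5)cc4)oc23)c(O)c1)c1ccc(OC(=O)OCc2ccccc2)cc1 | intermediate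
18 | tert-butyl (3S)-3-{4-[(benzyloxycarbonyl)oxy]phenyl}-3-[3,5-bis(benzyloxy)-4-(tri-O-benzylapigenin-8-yl)phenoxy]propanoate | CC(C)(C)OC(=O)C[C@H](Oc1cc(OCc2ccccc2)c(-c2c(OCc3ccccc3)cc(OCc3ccccc3)c3c(=O)cc(-c4ccc(OCc5ccccc5)cc4)oc23)c(OCc2ccccc2)c1)c1ccc(OC(=O)OCc2ccccc2)cc1 | intermediate
19 | (3S)-3-{4-[(benzyloxycarbonyl)oxy]phenyl}-3-[3,5-bis(benzyloxy)-4-(tri-O-benzylapigenin-8-yl)phenoxy]propanoic acid | OC(=O)C[C@H](Oc1cc(OCc2ccccc2)c(-c2c(OCc3ccccc3)cc(OCc3ccccc3)c3c(=O)cc(-c4ccc(OCc5ccccc5)cc4)oc23)c(OCc2ccccc2)c1)c1ccc(OC(=O)OCc2ccccc2)cc1 | intermediate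
20 | (2S)-5,7-bis(benzyloxy)-2-{4-[(benzyloxycarbonyl)oxy]phenyl}-6-{5,7-bis(benzyloxy)-2-[4-(benzyloxy)phenyl]-4-oxo-4H-chromen-8-yl}chroman-4-one | O=C1C[C@@H](c2ccc(OC(=O)OCc3ccccc3)cc2)Oc2cc(OCc3ccccc3)c(-c3c(OCc4ccccc4)cc(OCc4ccccc4)c4c(=O)cc(-c5ccc(OCc6ccccc6)cc5)oc34)c(OCc3ccccc3)c21 | intermediate
21 | (2S)-5,7-dihydroxy-2-(4-hydroxyphenyl)-6-[5,7-dihydroxy-2-(4-hydroxyphenyl)-4-oxo-4H-chromen-8-yl]chroman-4-one | O=C1C[C@@H](c2ccc(O)cc2)Oc2cc(O)c(-c3c(O)cc(O)c4c(=O)cc(-c5ccc(O)cc5)oc34)c(O)c21 | target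

Total step count: 14. Longest linear sequence: 11 steps (steps 1–7 and 11–14, from apigenin); the chiral C3 unit takes 3 steps (8–10).

Steps most likely to fail

Step 7. Acylation on oxygen (lactonisation of the C5 enolate to the 4-hydroxy-2-pyranone) or retro-Claisen cleavage of the diketone may outrun formation of the hindered benzylic carbanion. The fallback sets out from 3 and comes back at 11, forming the biaryl bond directly by cross-coupling. Phloroglucinol with MOMCl and iPr2NEt would give 1,3,5-tris(methoxymethoxy)benzene F1. Lithiation between two acetal oxygens (n-BuLi, THF, 0 °C) and transmetalation with ZnCl2 would give [2,4,6-tris(methoxymethoxy)phenyl]zinc chloride F2. Negishi coupling with 3 (Pd2(dba)3, SPhos, THF, 65 °C) should deliver 5,7-bis(benzyloxy)-2-[4-(benzyloxy)phenyl]-8-[2,4,6-tris(methoxymethoxy)phenyl]-4H-chromen-4-one F3. HCl in MeOH–THF at 40 °C would then remove the three acetals and give 11.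

Step 11. Poor discrimination between the para and the two ortho hydroxyls, made worse if β-elimination of the activated alcohol consumes 16, would give mixtures of ethers. The fallback sets out from 11 and comes back at 18, differentiating the hydroxyls by a temporary bulky silyl group before the chiral unit is introduced. TIPSCl and imidazole in DMF at 0 °C should silylate the unflanked hydroxyl and give 5,7-bis(benzyloxy)-2-[4-(benzyloxy)phenyl]-8-{2,6-dihydroxy-4-[(triisopropylsilyl)oxy]phenyl}-4H-chromen-4-one F4. BnBr and K2CO3 in DMF would benzylate the two flanked phenols to give 5,7-bis(benzyloxy)-2-[4-(benzyloxy)phenyl]-8-{2,6-bis(benzyloxy)-4-[(triisopropylsilyl)oxy]phenyl}-4H-chromen-4-one F5. Bu4NF buffered with AcOH (THF, 0 °C) would release the single para phenol 5,7-bis(benzyloxy)-2-[4-(benzyloxy)phenyl]-8-[2,6-bis(benzyloxy)-4-hydroxyphenyl]-4H-chromen-4-one F6. Its Mitsunobu reaction with 16 (PPh3, DIAD, THF) would give 18 directly.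

Step 2. Iodination at C6, or at both C6 and C8, instead of clean substitution at C8 would carry the wrong linkage through the route. The fallback sets out from 1 and comes back at 5 (replacing steps 1–3), delivering the carbon substituent from O7 by a sigmatropic shift. Allyl bromide (1.05 equiv) with K2CO3 in DMF at rt should alkylate the most acidic 7-OH and give 7-(allyloxy)-5-hydroxy-2-(4-hydroxyphenyl)-4H-chromen-4-one F7. BnBr and K2CO3 at 80 °C would give 7-(allyloxy)-5-(benzyloxy)-2-[4-(benzyloxy)phenyl]-4H-chromen-4-one F8. Heating in N,N-diethylaniline at 200 °C should move the allyl group to C8 by aromatic Claisen rearrangement, the ortho position favoured in 7-allyloxychromones, and give 8-allyl-5-(benzyloxy)-2-[4-(benzyloxy)phenyl]-7-hydroxy-4H-chromen-4-one F9. Benzylation of the freed 7-OH (BnBr, K2CO3, DMF) would give 5.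

Further compounds
F1 | step 7 | 1,3,5-tris(methoxymethoxy)benzene | COCOc1cc(OCOC)cc(OCOC)c1
F2 | step 7 | [2,4,6-tris(methoxymethoxy)phenyl]zinc chloride | COCOc1cc(OCOC)c([Zn]Cl)c(OCOC)c1
F3 | step 7 | 5,7-bis(benzyloxy)-2-[4-(benzyloxy)phenyl]-8-[2,4,6-tris(methoxymethoxy)phenyl]-4H-chromen-4-one | COCOc1cc(OCOC)c(-c2c(OCc3ccccc3)cc(OCc3ccccc3)c3c(=O)cc(-c4ccc(OCc5ccccc5)cc4)oc23)c(OCOC)c1
F4 | step 11 | 5,7-bis(benzyloxy)-2-[4-(benzyloxy)phenyl]-8-{2,6-dihydroxy-4-[(triisopropylsilyl)oxy]phenyl}-4H-chromen-4-one | CC(C)[Si](Oc1cc(O)c(-c2c(OCc3ccccc3)cc(OCc3ccccc3)c3c(=O)cc(-c4ccc(OCc5ccccc5)cc4)oc23)c(O)c1)(C(C)C)C(C)C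
F5 | step 11 | 5,7-bis(benzyloxy)-2-[4-(benzyloxy)phenyl]-8-{2,6-bis(benzyloxy)-4-[(triisopropylsilyl)oxy]phenyl}-4H-chromen-4-one | CC(C)[Si](Oc1cc(OCc2ccccc2)c(-c2c(OCc3ccccc3)cc(OCc3ccccc3)c3c(=O)cc(-c4ccc(OCc5ccccc5)cc4)oc23)c(OCc2ccccc2)c1)(C(C)C)C(C)C
F6 | step 11 | 5,7-bis(benzyloxy)-2-[4-(benzyloxy)phenyl]-8-[2,6-bis(benzyloxy)-4-hydroxyphenyl]-4H-chromen-4-one | Oc1cc(OCc2ccccc2)c(-c2c(OCc3ccccc3)cc(OCc3ccccc3)c3c(=O)cc(-c4ccc(OCc5ccccc5)cc4)oc23)c(OCc2ccccc2)c1
F7 | step 2 | 7-(allyloxy)-5-hydroxy-2-(4-hydroxyphenyl)-4H-chromen-4-one | C=CCOc1cc(O)c2c(=O)cc(-c3ccc(O)cc3)oc2c1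
F8 | step 2 | 7-(allyloxy)-5-(benzyloxy)-2-[4-(benzyloxy)phenyl]-4H-chromen-4-one | C=CCOc1cc(OCc2ccccc2)c2c(=O)cc(-c3ccc(OCc4ccccc4)cc3)oc2c1
F9 | step 2 | 8-allyl-5-(benzyloxy)-2-[4-(benzyloxy)phenyl]-7-hydroxy-4H-chromen-4-one | C=CCc1c(O)cc(OCc2ccccc2)c2c(=O)cc(-c3ccc(OCc4ccccc4)cc3)oc12
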